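## The problem

Target 27 is a resveratrol-type trimer in which two trans-2,3-diaryl-2,3-dihydrobenzofurans are joined through the C3–C5′ bond. C3 of the first unit is therefore a methine flanked by the fused ring A, by ring B and by C2. Ring A carries a hydroxyl at C6 and an (E)-4-hydroxystyryl group at C4, peri to the C3 aryl group. Ring B carries O1′, a hydroxyl at C7′ and the second dihydrofuran with a 3,5-dihydroxyphenyl group at C3′.

The four stereocentres fall into two remote pairs, (2S,3S) and (2R,3R). Within a pair the trans arrangement is the thermodynamic one. C3 (C3′) has no heteroatom and is configurationally robust, whereas C2 (C2′) is a para-oxygenated benzylic ether carbon that ionises under acid and closes again trans to its neighbour. Each C3 can thus correct its own C2, but neither pair can steer the other, so two independent sources of absolute configuration are needed.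

The fragile groups are the seven phenols, the two benzylic C–O bonds and above all the stilbene. Strong acid makes the stilbene alkylate ring B at C4′ or C6′, and a triplet sensitiser isomerises it. Base opens flavanone-type precursors to chalcones.

The feature that invites the key step is the following. O1, the (S)-configured C2 with its 4-oxygenated phenyl group, and ring A with oxygen at C6 and an exchangeable oxygen at C4 are the O1–C2–aryl unit and the phloroglucinol ring of natural (2S)-naringenin 1. Its heterocycle is exactly one carbon too large. Extruding the carbonyl carbon from that ring leaves it as a carboxyl group on C3, the atom that must later bond to ring B.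

## Retrosynthesis

**Stilbene last (27 ⇐ 26 ⇐ 22 + 25).** The seven O–acetyl bonds of heptaacetate 26 and then the C4–vinyl bond are cut, giving aryl triflate 22 and (E)-alkenylboronate 25. The stilbene is introduced at the very end because it tolerates neither the Lewis acid needed for ether cleavage nor the photocatalyst of the fragment union. A Suzuki–Miyaura coupling fixes the E geometry in the reagent, which a Wittig reaction at C4 would not. The forward reaction must achieve oxidative addition at a C4–O bond crowded by the C3 aryl group. Boronate 25 comes from 4-acetoxystyrene 23 and vinylboronate 24 by cross-metathesis.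

**Ether cleavage before the stilbene (22 ⇐ 21 ⇐ 20).** Six O–methyl bonds are cut on hexamethyl ether triflate 20. The triflate keeps C4 distinct from the six phenols of 21. Acetylation to 22 keeps phenolates out of the coupling and makes the intermediate easy to purify. This costs two simple steps and removes the one combination (boron tribromide plus stilbene) most likely to destroy the skeleton.

**Union at C3–C5′ (20 ⇐ 9 + 19).** Cutting this bond gives carboxylic acid 9 and aryl bromide 19, two halves of similar size that each carry one stereo pair. A Friedel–Crafts alkylation of ring B would not distinguish C5′ from C4′ and C6′. A decarboxylative arylation uses the carboxyl group the key step leaves on C3 and the halogen already on C5′. The forward step must react the bromide in preference to the C4 triflate and place the aryl group trans to the C2 aryl group.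

**Triflate before the union (9 ⇐ 8 ⇐ 7).** The C4 phenol of ester 7 is sulfonylated (8) before the ester is cleaved (9). A free, electron-rich phenolate would be oxidised by the photocatalyst. The triflate is both a protecting group for that step and the handle for the styryl group.

**Key cut, C3–C3a (7 ⇐ 4).** Ester 7 is traced to 3-diazoflavanone 4 by a Wolff ring contraction. The precursor already contains O1, C2 with its aryl group and ring A in the right oxidation pattern. An open-chain approach would have to create C2 enantioselectively next to an epimerisable ester. The forward reaction requires migration of the ring A carbon rather than hydride shift or O–H insertion.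

**Diazo ketone from the chiral pool (4 ⇐ 3 ⇐ 2 ⇐ 1).** The diazo group comes from oxime 3 (N–N bond cut), the oxime from dimethyl ether 2 (C3–N bond cut), and 2 from naringenin 1. Nitrosation under acid is chosen over base-mediated diazo transfer because a flavanone enolate expels O1 and destroys C2.

**Ring B unit (19 ⇐ 18 ⇐ 16 ⇐ 15 ⇐ 14 ⇐ 12 + 13; 12 ⇐ 10 + 11).** Bromide 19 is the C2′ epimer of cis compound 18. The C2′–C3′ bond of 18 is cut to the carbene derived from hydrazone 16 through diazo compound 17. This turns the dihydrofuran into a simple benzophenone 15 with an ortho 4-methoxybenzyl ether. Ketone 15 comes from carbinol 14, which is assembled from aldehyde 12 and Grignard reagent 13. Aldehyde 12 comes from 5-bromo-2-hydroxy-3-methoxybenzaldehyde 10 and 4-methoxybenzyl chloride 11. The forward insertion must set C3′, the only ring B centre that cannot be corrected later.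

## Roads not taken

**Alternative 1:** The ring B dihydrofuran is cut at O1′–C2′ and at the aryl bonds of C2′ and C3′, leading back to an (E)-alkenyl boronate on the ring B arene. Forward, its ate complex with the aryllithium carrying the C2′ aryl group meets the aryl triflate carrying the C3′ aryl group under a palladium catalyst with a chiral ferrocenyl bisphosphine. Migration from boron forms C2′–aryl and reductive elimination forms C3′–aryl, giving boronate A1.
- Merits: both ring B stereocentres and two C–aryl bonds arise in one catalytic step, and no cis-to-trans correction is needed. In this respect it is better than steps 10–12 of the chosen route.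
- Weak points: β-aryl alkenyl boronates with an ortho substituent are reluctant substrates. The benzylic C–B bond of A1 must be oxidised and the resulting 4-methoxybenzylic alcohol closed with inversion, where ionisation competes. The aryl chloride of A1 is a poorer partner for the union than bromide 19. The road offers nothing for ring A.
- Comparison: the chosen plan sets against it a carbene insertion developed on this substitution pattern and a ring A whose C2 comes from the chiral pool.

**Alternative 2:** Ring A itself is cut at C7a–C3a, C4–C5 and C6–C7. Forward, a ruthenium-catalysed (2+2+2) cycloaddition joins a tethered ynol ether and enyne with a boron-substituted alkyne, closing ring A and the fused dihydrofuran together to give boronate A2.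
- Merits: the styryl group is in place from the start, so no coupling at the crowded C4 is needed, and boron marks C6 for the hydroxyl. Regiochemical economy on ring A is better than in the chosen plan.
- Weak points: the tether must already hold C2 and C3 as an acyclic 1,2-diaryl unit of defined absolute configuration, for which the road names no source. Secondary benzylic ynol ethers are thermally and acid labile. The position of boron rests on steric control alone. The stilbene must survive the later construction of the second dihydrofuran on the C3 aryl group of A2 and all ether cleavages.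
- Comparison: the chosen plan sets against it stereocentres from naringenin and a stilbene that never meets acid or sensitiser.

**Alternative 3:** The ring B dihydrofuran is cut at C2′–C3′ and O1′–C2′. Forward, base generates the ring B ortho-quinone methide from a 2-(sulfonylbenzyl)phenol, a chiral 4-methoxybenzyl sulfonium ylide adds to its exocyclic carbon, and the phenoxide displaces the sulfide, giving A3. A3 is the same compound as bromide 19.
- Merits: the trans isomer forms directly, in about three steps from aldehyde 10 instead of six, without a diazo compound or an epimerisation. It is shorter than steps 7–12.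
- Weak points: absolute control depends on a stoichiometric chiral sulfide and on face selection at a planar, short-lived quinone methide by a semi-stabilised ylide. This is much less secured than catalytic carbene insertion, and C3′ is the centre that cannot be repaired. It addresses ring B only.
- Comparison: because it ends at 19, it could replace steps 7–12 without touching the rest. The chosen plan prefers catalytic, better-secured control of C3′.

Key step: step 4

Assumption: naringenin 1 is used as the single (2S) enantiomer, and the sense of induction of Rh2(R-PTAD)4 in step 11 is taken by analogy with related donor/donor carbene insertions; should it give the 3S series, the antipode Rh2(S-PTAD)4 is used and nothing else changes.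

## Route

Step 1
Reactants: 1 (2S)-naringenin
Product: 2 (2S)-5-hydroxy-7-methoxy-2-(4-methoxyphenyl)chroman-4-one
Conditions: MeOH, PPh3, DIAD, THF, 0 °C to rt
Reagents that add atoms: methanol (CO)
Why: Mitsunobu etherification of phenols: the 7- and 4′-hydroxyls are activated, while the 5-hydroxyl is tied up in a hydrogen bond to the C4 carbonyl and stays free; no flavanone enolate forms under these near-neutral conditions, so C2 is not exposed to ring opening to the chalcone.

Step 2
Reactants: 2 (2S)-5-hydroxy-7-methoxy-2-(4-methoxyphenyl)chroman-4-one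
Product: 3 (2R)-5-hydroxy-3-(hydroxyimino)-7-methoxy-2-(4-methoxyphenyl)chroman-4-one
Conditions: i-AmONO, HCl, EtOH–THF, 0 °C
Reagents that add atoms: isoamyl nitrite (CC(C)CCON=O)
Why: Acid-mediated α-nitrosation of a ketone, the classical entry to 3-oximinoflavanones: the enol is captured at C3 and the nitroso compound tautomerises to the oxime, with no enolate that could expel O1. C2 keeps its arrangement in space; the descriptor becomes R only because C3 now outranks the aryl group.

Step 3
Reactants: 3 (2R)-5-hydroxy-3-(hydroxyimino)-7-methoxy-2-(4-methoxyphenyl)chroman-4-one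
Product: 4 (2R)-3-diazo-5-hydroxy-7-methoxy-2-(4-methoxyphenyl)chroman-4-one
Conditions: NH3 (aq), NaOCl (chloramine preformed), NaOH, THF–H2O, 0 °C
Reagents that add atoms: ammonia (N), which NaOCl converts in the flask into chloramine (NCl), the reagent that delivers the nitrogen atom
Why: Forster reaction: the oximate nitrogen is aminated by chloramine and loss of water gives the α-diazo ketone, as with 2-oximino-1-indanone and 16-oximino-17-keto steroids. Chloramine is preformed so that no free hypochlorite meets the phenolate ring, and C3 carries no hydrogen, so base cannot open the ring.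

Step 4
Reactants: 4 (2R)-3-diazo-5-hydroxy-7-methoxy-2-(4-methoxyphenyl)chroman-4-one
Product: 7 methyl (2S,3S)-4-hydroxy-6-methoxy-2-(4-methoxyphenyl)-2,3-dihydrobenzofuran-3-carboxylate, via ketene 5 (not isolated), via cis ester 6 (not isolated)
Conditions: hν (365 nm), MeOH, 15 °C; then DBU, 40 °C
Reagents that add atoms: methanol (CO)
Why: Photochemical Wolff rearrangement used as a ring contraction of a cyclic 2-diazo ketone; the closest known cases are 2-diazo-1-indanone, 2-diazo-1-tetralones and 3-diazochroman-4-ones, which give ring-contracted arylacetic esters on irradiation in methanol. Excitation of 4, whose diazo and carbonyl groups are locked s-cis by the ring, expels N2 while the ring A carbon C4a shifts from the carbonyl carbon to the diazo carbon, so ketene 5 forms without a long-lived free carbene. This 1,2-shift creates the C3–C3a bond and closes the dihydrofuran by contraction: the six-membered ring O1–C2–C3–C4–C4a–C8a becomes the five-membered ring O1–C2–C3–C3a–C7a with the old carbonyl carbon extruded as the exocyclic ketene carbon; no open chain is cyclised. Methanol adds to the ketene and the ester enol is protonated at C3 mainly from the face opposite the C2 aryl group, which gives cis ester 6 first; DBU then equilibrates C3 through the ester enolate to trans ester 7, so the new stereocentre is under thermodynamic control by C2. C2 is a spectator: none of its bonds is broken, and β-elimination of O1 from the C3 enolate would be the reverse of a 5-endo-trig closure. The step needs aryl migration to win over the 1,2-hydride shift from C2 (which would give the flavone) and over O–H insertion into methanol; direct irradiation of the locked diazo ketone, without metal or sensitiser, favours the concerted migration of the electron-rich aryl carbon. The chelated C5 hydroxyl does not take part and appears as the C4 phenol of 7.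

Step 5
Reactants: 7 methyl (2S,3S)-4-hydroxy-6-methoxy-2-(4-methoxyphenyl)-2,3-dihydrobenzofuran-3-carboxylate
Product: 8 methyl (2S,3S)-6-methoxy-2-(4-methoxyphenyl)-4-{[(trifluoromethyl)sulfonyl]oxy}-2,3-dihydrobenzofuran-3-carboxylate
Conditions: Tf2O, pyridine, CH2Cl2, −20 to 0 °C
Reagents that add atoms: trifluoromethanesulfonic anhydride (O=S(=O)(OS(=O)(=O)C(F)(F)F)C(F)(F)F)
Why: Sulfonylation of the peri phenol: it marks C4 for the later styryl coupling and removes an oxidisable phenolate from the photoredox step; pyridine is too weak to enolise the ester.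

Step 6
Reactants: 8 methyl (2S,3S)-6-methoxy-2-(4-methoxyphenyl)-4-{[(trifluoromethyl)sulfonyl]oxy}-2,3-dihydrobenzofuran-3-carboxylate
Product: 9 (2S,3S)-6-methoxy-2-(4-methoxyphenyl)-4-{[(trifluoromethyl)sulfonyl]oxy}-2,3-dihydrobenzofuran-3-carboxylic acid
Conditions: Me3SnOH, ClCH2CH2Cl, 80 °C; 1 M HCl work-up
Reagents that add atoms: trimethyltin hydroxide (C[Sn](C)(C)O), which supplies the hydroxyl oxygen of the acid
Why: Me3SnOH-mediated cleavage of a hindered methyl ester, a mild method for base-sensitive esters: it avoids hydroxide, which would attack the aryl triflate at sulfur and could open the dihydrofuran by β-elimination. The configuration at C3 is immaterial from here on and C2 is not touched.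

Step 7
Reactants: 10 5-bromo-2-hydroxy-3-methoxybenzaldehyde; 11 4-methoxybenzyl chloride
Product: 12 5-bromo-3-methoxy-2-[(4-methoxybenzyl)oxy]benzaldehyde
Conditions: K2CO3, n-Bu4NI (cat.), DMF, 50 °C
Reagents that add atoms: none
Why: Williamson etherification of the phenol; it installs the benzylic methylene that becomes C2′ with its 4-methoxyphenyl group.

Step 8
Reactants: 12 5-bromo-3-methoxy-2-[(4-methoxybenzyl)oxy]benzaldehyde; 13 3,5-dimethoxyphenylmagnesium chloride
Product: 14 {5-bromo-3-methoxy-2-[(4-methoxybenzyl)oxy]phenyl}(3,5-dimethoxyphenyl)methanol (racemic)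
Conditions: THF, −78 to 0 °C; aq. NH4Cl
Reagents that add atoms: none
Why: Grignard addition to the aldehyde, which at low temperature is much faster than halogen–magnesium exchange at the aryl bromide; the racemic carbinol centre is removed in step 9.

Step 9
Reactants: 14 {5-bromo-3-methoxy-2-[(4-methoxybenzyl)oxy]phenyl}(3,5-dimethoxyphenyl)methanol
Product: 15 {5-bromo-3-methoxy-2-[(4-methoxybenzyl)oxy]phenyl}(3,5-dimethoxyphenyl)methanone
Conditions: MnO2, CH2Cl2, rt
Reagents that add atoms: none
Why: MnO2 oxidation of a doubly benzylic alcohol to the benzophenone; the 4-methoxybenzyl ether and the aryl bromide are inert.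

Step 10
Reactants: 15 {5-bromo-3-methoxy-2-[(4-methoxybenzyl)oxy]phenyl}(3,5-dimethoxyphenyl)methanone
Product: 16 {5-bromo-3-methoxy-2-[(4-methoxybenzyl)oxy]phenyl}(3,5-dimethoxyphenyl)methanone hydrazone (E/Z mixture)
Conditions: N2H4·H2O (excess), AcOH (cat.), EtOH, 80 °C
Reagents that add atoms: hydrazine (NN)
Why: Hydrazone formation from a diaryl ketone; the excess of hydrazine suppresses azine formation and the E/Z ratio is of no consequence.

Step 11
Reactants: 16 {5-bromo-3-methoxy-2-[(4-methoxybenzyl)oxy]phenyl}(3,5-dimethoxyphenyl)methanone hydrazone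
Product: 18 (2S,3R)-5-bromo-3-(3,5-dimethoxyphenyl)-7-methoxy-2-(4-methoxyphenyl)-2,3-dihydrobenzofuran, via diaryldiazomethane 17 (not isolated)
Conditions: MnO2, CH2Cl2, 0 °C; filter; Rh2(R-PTAD)4 (1 mol %), CH2Cl2, 0 °C
Reagents that add atoms: none
Why: MnO2 dehydrogenates the hydrazone to diaryldiazomethane 17, and the donor/donor carbene formed on the divalent rhodium dimer inserts enantioselectively into the benzylic ether C–H bond (1,5-insertion), a reaction developed for 2-benzyloxybenzophenone hydrazones of this kind. The chiral carboxylate ligands set C3′ and the concerted insertion gives the cis-2,3-diaryl product; the ether methylene, activated by oxygen and the 4-methoxyphenyl ring, is the only C–H bond reachable through a five-membered transition state.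

Step 12
Reactants: 18 (2S,3R)-5-bromo-3-(3,5-dimethoxyphenyl)-7-methoxy-2-(4-methoxyphenyl)-2,3-dihydrobenzofuran
Product: 19 (2R,3R)-5-bromo-3-(3,5-dimethoxyphenyl)-7-methoxy-2-(4-methoxyphenyl)-2,3-dihydrobenzofuran
Conditions: CF3CO2H, CH2Cl2 (dilute), 0 °C to rt
Reagents that add atoms: none
Why: Acid-mediated epimerisation at C2′ of a 2-(4-methoxyphenyl)dihydrobenzofuran: reversible ionisation of the benzylic C2′–O1′ bond to the 4-methoxybenzyl cation and re-closure by the phenol lead to the more stable trans isomer. C3′ has no heteroatom and does not take part, so the 3R centre from step 11 dictates 2R.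

Step 13
Reactants: 9 (2S,3S)-6-methoxy-2-(4-methoxyphenyl)-4-{[(trifluoromethyl)sulfonyl]oxy}-2,3-dihydrobenzofuran-3-carboxylic acid; 19 (2R,3R)-5-bromo-3-(3,5-dimethoxyphenyl)-7-methoxy-2-(4-methoxyphenyl)-2,3-dihydrobenzofuran
Product: 20 (2S,3S)-3-[(2R,3R)-3-(3,5-dimethoxyphenyl)-7-methoxy-2-(4-methoxyphenyl)-2,3-dihydrobenzofuran-5-yl]-6-methoxy-2-(4-methoxyphenyl)-2,3-dihydrobenzofuran-4-yl trifluoromethanesulfonate
Conditions: Ir[dF(CF3)ppy]2(dtbbpy)PF6 (2 mol %), NiCl2(dme) (10 mol %), dtbbpy (15 mol %), Cs2CO3, DMF, blue LEDs (450 nm), rt
Reagents that add atoms: none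
Why: Nickel/photoredox decarboxylative arylation of a secondary benzylic carboxylic acid with an aryl bromide: the caesium carboxylate of 9 is oxidised by the excited trivalent iridium complex, CO2 is lost, and the C3 radical is captured by the arylnickel bromide formed from 19 and zerovalent nickel; reductive elimination forms C3–C5′. Bipyridine-ligated zerovalent nickel adds to aryl bromides in preference to aryl triflates, here an electron-rich and ortho-substituted one, which lets the C4 triflate be carried. Radical capture is reversible and the aryl group is delivered to the face of C3 opposite the C2 aryl group, so C2 sets C3 as S; ring opening of the radical by β-scission of C2–O1 would be the reverse of a 5-endo closure and is slow.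

Step 14
Reactants: 20 (2S,3S)-3-[(2R,3R)-3-(3,5-dimethoxyphenyl)-7-methoxy-2-(4-methoxyphenyl)-2,3-dihydrobenzofuran-5-yl]-6-methoxy-2-(4-methoxyphenyl)-2,3-dihydrobenzofuran-4-yl trifluoromethanesulfonate
Product: 21 (2S,3S)-3-[(2R,3R)-3-(3,5-dihydroxyphenyl)-7-hydroxy-2-(4-hydroxyphenyl)-2,3-dihydrobenzofuran-5-yl]-6-hydroxy-2-(4-hydroxyphenyl)-2,3-dihydrobenzofuran-4-yl trifluoromethanesulfonate
Conditions: BBr3 (excess), CH2Cl2, −78 °C to rt; MeOH, then H2O
Reagents that add atoms: none
Why: BBr3 cleavage of aryl methyl ethers, to which aryl triflates are inert. With no alkene present the only acid-labile sites are the two benzylic C2–O bonds; these can open only reversibly, since no arene carbon can reach either benzylic cation except through a four-membered ring, and they re-close trans on work-up under control of C3 and C3′.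

Step 15
Reactants: 21 (2S,3S)-3-[(2R,3R)-3-(3,5-dihydroxyphenyl)-7-hydroxy-2-(4-hydroxyphenyl)-2,3-dihydrobenzofuran-5-yl]-6-hydroxy-2-(4-hydroxyphenyl)-2,3-dihydrobenzofuran-4-yl trifluoromethanesulfonate
Product: 22 hexaacetate of 21 (all six phenols acetylated, triflate retained)
Conditions: Ac2O, pyridine, DMAP (cat.), CH2Cl2, rt
Reagents that add atoms: acetic anhydride (CC(=O)OC(C)=O)
Why: Acetylation of phenols; it gives an air-stable intermediate that can be chromatographed and keeps phenolates out of the cross-coupling.

Step 16
Reactants: 23 4-acetoxystyrene; 24 4,4,5,5-tetramethyl-2-vinyl-1,3,2-dioxaborolane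
Product: 25 4-[(E)-2-(4,4,5,5-tetramethyl-1,3,2-dioxaborolan-2-yl)ethenyl]phenyl acetate
Conditions: RuCl2(=CHPh)(PCy3)(H2IMes) (second-generation Grubbs catalyst, 3 mol %), CH2Cl2, 40 °C
Reagents that add atoms: none
Why: Olefin cross-metathesis of a styrene with vinylboronic acid pinacol ester, which gives (E)-2-arylvinylboronates with high E selectivity for steric reasons.

Step 17
Reactants: 22 hexaacetate triflate; 25 4-[(E)-2-(4,4,5,5-tetramethyl-1,3,2-dioxaborolan-2-yl)ethenyl]phenyl acetate
Product: 26 heptaacetate of 27
Conditions: Pd(OAc)2 (5 mol %), SPhos (10 mol %), K3PO4, toluene–H2O, 70 °C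
Reagents that add atoms: none
Why: Suzuki–Miyaura coupling of an aryl triflate with an (E)-alkenylboronate, with retention of alkene geometry; the biaryl dialkylphosphine helps zerovalent palladium add to the crowded C4–O bond. Any acetate lost to the base does no harm, since all are removed in step 18.

Step 18
Reactants: 26 heptaacetate of 27
Product: 27 (2S,3S)-3-[(2R,3R)-3-(3,5-dihydroxyphenyl)-7-hydroxy-2-(4-hydroxyphenyl)-2,3-dihydrobenzofuran-5-yl]-2-(4-hydroxyphenyl)-4-[(E)-2-(4-hydroxyphenyl)ethenyl]-2,3-dihydrobenzofuran-6-ol (CNP0172909.1)
Conditions: K2CO3 (cat.), MeOH–THF, 0 °C to rt, argon, dark; then AcOH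
Reagents that add atoms: none
Why: Base-catalysed transesterification of aryl acetates by methanol, easy because phenoxides are good leaving groups. No acid is present, so the stilbene cannot alkylate ring B, and exclusion of air and light protects the polyphenolic stilbene.

## Compound list

1 | (2S)-naringenin | O=C1C[C@@H](c2ccc(O)cc2)Oc2cc(O)cc(O)c12 | starting material
2 | (2S)-5-hydroxy-7-methoxy-2-(4-methoxyphenyl)chroman-4-one | O=C1C[C@@H](c2ccc(OC)cc2)Oc2cc(OC)cc(O)c12 | intermediate
3 | (2R)-5-hydroxy-3-(hydroxyimino)-7-methoxy-2-(4-methoxyphenyl)chroman-4-one | O=C1C(=NO)[C@@H](c2ccc(OC)cc2)Oc2cc(OC)cc(O)c12 | intermediate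
4 | (2R)-3-diazo-5-hydroxy-7-methoxy-2-(4-methoxyphenyl)chroman-4-one | O=C1C(=[N+]=[N-])[C@@H](c2ccc(OC)cc2)Oc2cc(OC)cc(O)c12 | intermediate
5 | (2R)-4-hydroxy-6-methoxy-2-(4-methoxyphenyl)-3-(oxomethylidene)-2,3-dihydrobenzofuran (ketene) | O=C=C1[C@@H](c2ccc(OC)cc2)Oc2cc(OC)cc(O)c12 | intermediate
6 | methyl (2S,3R)-4-hydroxy-6-methoxy-2-(4-methoxyphenyl)-2,3-dihydrobenzofuran-3-carboxylate (cis) | Oc1cc(OC)cc2c1[C@@H](C(=O)OC)[C@@H](c1ccc(OC)cc1)O2 | intermediate
7 | methyl (2S,3S)-4-hydroxy-6-methoxy-2-(4-methoxyphenyl)-2,3-dihydrobenzofuran-3-carboxylate (trans) | Oc1cc(OC)cc2c1[C@H](C(=O)OC)[C@@H](c1ccc(OC)cc1)O2 | intermediate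
8 | methyl (2S,3S)-6-methoxy-2-(4-methoxyphenyl)-4-{[(trifluoromethyl)sulfonyl]oxy}-2,3-dihydrobenzofuran-3-carboxylate | O=S(=O)(Oc1cc(OC)cc2c1[C@H](C(=O)OC)[C@@H](c1ccc(OC)cc1)O2)C(F)(F)F | intermediate
9 | (2S,3S)-6-methoxy-2-(4-methoxyphenyl)-4-{[(trifluoromethyl)sulfonyl]oxy}-2,3-dihydrobenzofuran-3-carboxylic acid | O=S(=O)(Oc1cc(OC)cc2c1[C@H](C(=O)O)[C@@H](c1ccc(OC)cc1)O2)C(F)(F)F | intermediate
10 | 5-bromo-2-hydroxy-3-methoxybenzaldehyde | COc1cc(Br)cc(C=O)c1O | starting material
11 | 4-methoxybenzyl chloride | COc1ccc(CCl)cc1 | starting material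
12 | 5-bromo-3-methoxy-2-[(4-methoxybenzyl)oxy]benzaldehyde | COc1ccc(COc2c(OC)cc(Br)cc2C=O)cc1 | intermediate
13 | 3,5-dimethoxyphenylmagnesium chloride | COc1cc(OC)cc([Mg]Cl)c1 | starting material
14 | {5-bromo-3-methoxy-2-[(4-methoxybenzyl)oxy]phenyl}(3,5-dimethoxyphenyl)methanol (racemic) | COc1ccc(COc2c(OC)cc(Br)cc2C(O)c2cc(OC)cc(OC)c2)cc1 | intermediate
15 | {5-bromo-3-methoxy-2-[(4-methoxybenzyl)oxy]phenyl}(3,5-dimethoxyphenyl)methanone | COc1ccc(COc2c(OC)cc(Br)cc2C(=O)c2cc(OC)cc(OC)c2)cc1 | intermediate
16 | hydrazone of 15 | COc1ccc(COc2c(OC)cc(Br)cc2C(=NN)c2cc(OC)cc(OC)c2)cc1 | intermediate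
17 | 5-bromo-1-[diazo(3,5-dimethoxyphenyl)methyl]-3-methoxy-2-[(4-methoxybenzyl)oxy]benzene | COc1ccc(COc2c(OC)cc(Br)cc2C(=[N+]=[N-])c2cc(OC)cc(OC)c2)cc1 | intermediate
18 | (2S,3R)-5-bromo-3-(3,5-dimethoxyphenyl)-7-methoxy-2-(4-methoxyphenyl)-2,3-dihydrobenzofuran (cis) | Brc1cc(OC)c2c(c1)[C@@H](c1cc(OC)cc(OC)c1)[C@@H](c1ccc(OC)cc1)O2 | intermediate
19 | (2R,3R)-5-bromo-3-(3,5-dimethoxyphenyl)-7-methoxy-2-(4-methoxyphenyl)-2,3-dihydrobenzofuran (trans) | Brc1cc(OC)c2c(c1)[C@@H](c1cc(OC)cc(OC)c1)[C@H](c1ccc(OC)cc1)O2 | intermediate
20 | (2S,3S)-3-[(2R,3R)-3-(3,5-dimethoxyphenyl)-7-methoxy-2-(4-methoxyphenyl)-2,3-dihydrobenzofuran-5-yl]-6-methoxy-2-(4-methoxyphenyl)-2,3-dihydrobenzofuran-4-yl trifluoromethanesulfonate | FC(F)(F)S(=O)(=O)Oc1cc(OC)cc2c1[C@H](c1cc(OC)c3c(c1)[C@@H](c1cc(OC)cc(OC)c1)[C@H](c1ccc(OC)cc1)O3)[C@@H](c1ccc(OC)cc1)O2 | intermediate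
21 | (2S,3S)-3-[(2R,3R)-3-(3,5-dihydroxyphenyl)-7-hydroxy-2-(4-hydroxyphenyl)-2,3-dihydrobenzofuran-5-yl]-6-hydroxy-2-(4-hydroxyphenyl)-2,3-dihydrobenzofuran-4-yl trifluoromethanesulfonate | FC(F)(F)S(=O)(=O)Oc1cc(O)cc2c1[C@H](c1cc(O)c3c(c1)[C@@H](c1cc(O)cc(O)c1)[C@H](c1ccc(O)cc1)O3)[C@@H](c1ccc(O)cc1)O2 | intermediate
22 | hexaacetate of 21 | FC(F)(F)S(=O)(=O)Oc1cc(OC(C)=O)cc2c1[C@H](c1cc(OC(C)=O)c3c(c1)[C@@H](c1cc(OC(C)=O)cc(OC(C)=O)c1)[C@H](c1ccc(OC(C)=O)cc1)O3)[C@@H](c1ccc(OC(C)=O)cc1)O2 | intermediate
23 | 4-acetoxystyrene | CC(=O)Oc1ccc(C=C)cc1 | starting material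
24 | 4,4,5,5-tetramethyl-2-vinyl-1,3,2-dioxaborolane | C=CB1OC(C)(C)C(C)(C)O1 | starting material
25 | 4-[(E)-2-(4,4,5,5-tetramethyl-1,3,2-dioxaborolan-2-yl)ethenyl]phenyl acetate | CC(=O)Oc1ccc(/C=C/B2OC(C)(C)C(C)(C)O2)cc1 | intermediate
26 | heptaacetate of 27 | CC(=O)Oc1ccc(/C=C/c2cc(OC(C)=O)cc3c2[C@H](c2cc(OC(C)=O)c4c(c2)[C@@H](c2cc(OC(C)=O)cc(OC(C)=O)c2)[C@H](c2ccc(OC(C)=O)cc2)O4)[C@@H](c2ccc(OC(C)=O)cc2)O3)cc1 | intermediate
27 | (2S,3S)-3-[(2R,3R)-3-(3,5-dihydroxyphenyl)-7-hydroxy-2-(4-hydroxyphenyl)-2,3-dihydrobenzofuran-5-yl]-2-(4-hydroxyphenyl)-4-[(E)-2-(4-hydroxyphenyl)ethenyl]-2,3-dihydrobenzofuran-6-ol | Oc1ccc(/C=C/c2cc(O)cc3c2[C@H](c2cc(O)c4c(c2)[C@@H](c2cc(O)cc(O)c2)[C@H](c2ccc(O)cc2)O4)[C@@H](c2ccc(O)cc2)O3)cc1 | target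

## Step count and least certain steps

Total: 18 steps. Longest linear sequence: 11 steps (steps 1–6, 13–15, 17 and 18; the ring B branch, steps 7–12 followed by 13–15, 17 and 18, is equally long).

**Step 4 (key step).** The most likely failure is diversion of the excited diazo ketone before the aryl shift: a 1,2-hydride shift from C2 would give the flavone, and insertion into the O–H bond of methanol would give a 3-methoxyflavanone. C2–H is benzylic and next to oxygen, and the phenolic chromophore may also absorb competitively and slow the photolysis. The fallback is the oxidative ring contraction of flavanone 2 itself with PhI(OAc)2 and H2SO4 in trimethyl orthoformate. This is a known hypervalent-iodine rearrangement of flavanones in which the same ring A carbon migrates from C4 to C3 and the methyl ester forms directly. It sets out from 2 and comes back at 7, bypassing 3 and 4, and makes no new isolated compound. Its own weakness, competing migration of the 4-methoxyphenyl group from C2 to C3, is why it is second choice.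

**Step 13.** Three things may go wrong. Nickel may add oxidatively to the C4–O triflate bond of 9 or 20, leading to oligomers. Oxidative addition to the electron-rich bromide 19 may be so slow that the C3 radical is lost to hydrogen abstraction or dimerisation. Face selection at C3 may be incomplete. Any cis isomer must be removed before step 14, since acid would turn it into the wrong trans series by inverting C2. The fallback is a thermal decarboxylative arylation through a redox-active ester. Acid 9 is condensed with N-hydroxyphthalimide and a carbodiimide to the N-hydroxyphthalimide ester F1. Bromide 19 is converted by bromine–lithium exchange with t-BuLi and transmetalation with ZnCl2 into the arylzinc chloride F2. The two are joined with Fe(acac)3 and 1,2-bis(diphenylphosphino)benzene, a catalyst that needs no oxidative addition to an aryl halide and leaves aryl triflates alone. This sets out from 9 and 19 and comes back at 20.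

**Step 2 (with step 3).** Nitrosation may occur on the electron-rich phenolic ring A instead of at C3. Under acid, oxime 3 may tautomerise toward the 3-hydroxyaminoflavone with loss of C2. The ring may be chlorinated in the Forster step. The fallback is detrifluoroacetylative diazo transfer. Ketone 2 is treated with two equivalents of LiN(SiMe3)2 at −78 °C and 2,2,2-trifluoroethyl trifluoroacetate to give (2S)-5-hydroxy-7-methoxy-2-(4-methoxyphenyl)-3-(trifluoroacetyl)chroman-4-one F3. MsN3 and Et3N in aqueous MeCN then give the diazo ketone. The phenolate formed first makes O1 a poorer leaving group, and the enolate is kept cold to limit opening to the chalcone. This sets out from 2 and comes back at 4, bypassing 3.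

**Step 12.** After ionisation at C2′ the cation may lose the C3′ proton to give a triarylethene, whose re-protonation would erode enantiopurity. It may also alkylate a dimethoxyphenyl ring of a second molecule instead of re-closing. The fallback drops the separate protic-acid equilibration. Cis bromide 18 is coupled with 9 under the conditions of step 13 to give the C2′ epimer of triflate 20, (2S,3S)-3-[(2S,3R)-3-(3,5-dimethoxyphenyl)-7-methoxy-2-(4-methoxyphenyl)-2,3-dihydrobenzofuran-5-yl]-6-methoxy-2-(4-methoxyphenyl)-2,3-dihydrobenzofuran-4-yl trifluoromethanesulfonate F4. The BBr3 treatment of step 14 cleaves the C2′–O1′ benzylic ether along with the methyl ethers, and the phenol re-closes trans on work-up. This sets out from 18 and comes back at 21.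

**Step 17.** Oxidative addition at the crowded C4–O bond may be slow. The electron-rich alkenylboronate 25 may meanwhile undergo protodeboronation, and the base may strip acetates. The fallback forms the same bond without a boron reagent, by a Mizoroki–Heck reaction of triflate 22 with 4-acetoxystyrene 23 (Pd(OAc)2, P(o-tol)3, NaOAc, LiCl, DMF, 90 °C), the chloride enforcing the neutral pathway that arylates the terminal carbon. This sets out from 22 and 23 and comes back at 26, with no new compound.

## Further compounds

F0 | step 4 | none | none
F1 | step 13 | 1,3-dioxoisoindolin-2-yl (2S,3S)-6-methoxy-2-(4-methoxyphenyl)-4-{[(trifluoromethyl)sulfonyl]oxy}-2,3-dihydrobenzofuran-3-carboxylate | O=S(=O)(Oc1cc(OC)cc2c1[C@H](C(=O)ON1C(=O)c3ccccc3C1=O)[C@@H](c1ccc(OC)cc1)O2)C(F)(F)F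
F2 | step 13 | [(2R,3R)-3-(3,5-dimethoxyphenyl)-7-methoxy-2-(4-methoxyphenyl)-2,3-dihydrobenzofuran-5-yl]zinc chloride | Cl[Zn]c1cc(OC)c2c(c1)[C@@H](c1cc(OC)cc(OC)c1)[C@H](c1ccc(OC)cc1)O2
F3 | step 2 | (2S)-5-hydroxy-7-methoxy-2-(4-methoxyphenyl)-3-(trifluoroacetyl)chroman-4-one (C3 epimers or enol) | O=C1C(C(=O)C(F)(F)F)[C@@H](c2ccc(OC)cc2)Oc2cc(OC)cc(O)c12
F4 | step 12 | (2S,3S)-3-[(2S,3R)-3-(3,5-dimethoxyphenyl)-7-methoxy-2-(4-methoxyphenyl)-2,3-dihydrobenzofuran-5-yl]-6-methoxy-2-(4-methoxyphenyl)-2,3-dihydrobenzofuran-4-yl trifluoromethanesulfonate | FC(F)(F)S(=O)(=O)Oc1cc(OC)cc2c1[C@H](c1cc(OC)c3c(c1)[C@@H](c1cc(OC)cc(OC)c1)[C@@H](c1ccc(OC)cc1)O3)[C@@H](c1ccc(OC)cc1)O2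
F0 | step 17 | none | none
A1 | alternative 1 | 2-[(1S,2R)-2-[5-chloro-3-methoxy-2-(methoxymethoxy)phenyl]-2-(3,5-dimethoxyphenyl)-1-(4-methoxyphenyl)ethyl]-4,4,5,5-tetramethyl-1,3,2-dioxaborolane | COCOc1c(OC)cc(Cl)cc1[C@@H](c1cc(OC)cc(OC)c1)[C@@H](c1ccc(OC)cc1)B1OC(C)(C)C(C)(C)O1
A2 | alternative 2 | 2-[(2S,3S)-3-[3-methoxy-4-(methoxymethoxy)phenyl]-2-(4-methoxyphenyl)-4-[(E)-2-(4-methoxyphenyl)ethenyl]-2,3-dihydrobenzofuran-6-yl]-4,4,5,5-tetramethyl-1,3,2-dioxaborolane | COc1ccc(/C=C/c2cc(B3OC(C)(C)C(C)(C)O3)cc3c2[C@H](c2ccc(OCOC)c(OC)c2)[C@@H](c2ccc(OC)cc2)O3)cc1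
A3 | alternative 3 | (2R,3R)-5-bromo-3-(3,5-dimethoxyphenyl)-7-methoxy-2-(4-methoxyphenyl)-2,3-dihydrobenzofuran | Brc1cc(OC)c2c(c1)[C@@H](c1cc(OC)cc(OC)c1)[C@H](c1ccc(OC)cc1)O2
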